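At 35 °C, a charge of 0.250 M of partner gives target a mean life of 10.1 min, and the reading comes at 15 min.

| flask | substrate | partner | temperature | time |
|---|---|---|---|---|
| Thursday's | 0.25 M | 0.250 M | 5 °C | 15 min |
| Saturday's | 0.25 M | 0.250 M | 35 °C | 15 min |
| Wednesday's | 0.25 M | 0.250 M | 65 °C | 15 min |

    substrate + partner → target, rate k1*[substrate]*[partner]^0.5 (k1 = 0.0022 /M^0.5/s, Ea1 = 54.0 kJ/mol)
    2 substrate → self-condensation product (k2 = 0.12 /M/s, Ea2 = 67.0 kJ/mol)
    partner + target → over-reaction product (k3 = 0.0066 /M/s, Ea3 = 51.0 kJ/mol)
    (constants at 35 °C)

- in percentages every species weighs as the substrate in it: one self-condensation product counts as two
- a doubled species enters its step squared and goes two at a time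
- the list of constants is for 35 °C, to be carried to other temperatures by the activation energies

- the flask with the highest share of target in all that became target or over-reaction product ("all alike" if they lie within 1.5 percentage points) (Thursday's / Saturday's / Wednesday's / all alike)
- share of target in all that became target or over-reaction product, Thursday's
- share of target in all that became target or over-reaction product, Saturday's
- share of target in all that became target or over-reaction product, Wednesday's

The share asked for divides target by target plus over-reaction product, which together count the target ever born, so the amount born cancels. What remains is the fate of a target molecule once it has formed. Partner stays close to its charge: at the start of Thursday's flask substrate goes to self-condensation product 32 times as fast as to target. Target therefore decays by a pseudo-first-order law with life 1/(k3 c_partner), with k3 carried to each temperature by its activation energy. That life is 86.4 min in Thursday's flask and 1.73 min in Wednesday's.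

Two times now stand against each other: the reading time and this life. Their ratio in Thursday's flask is 0.174, and this ratio, the exposure, is 1.48 in Saturday's and 8.68 in Wednesday's, so the exposure is greater in Wednesday's flask than in Saturday's, and greater in Saturday's than in Thursday's. The other steps change the share through the age of target at the reading. A molecule born at the start survives as e to the minus exposure, and later ones survive better, so this is a floor: 84.1% for Thursday's, 22.7% for Saturday's and 0.0169% for Wednesday's. The floors rank Thursday's first, and this reckoning goes no further.

The forecast gives values rather than floors: Thursday's first, with 90% (87% to 92%), 36% (31% to 41%) and 0.2% (0.05% to 1%). Its ground is that “the over-reaction's pseudo-first-order lifetime sets how much survives”.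

The simulation gives Thursday's first, with 90.2%, then 35.5% for Saturday's and 0.181% for Wednesday's, each inside the forecast's range. Thursday's flask keeps its target because the run is short against that life: left ten times as long, to 150 min, its share falls from 90.2% to 32.7%. Thursday's exposure at that time is 1.74, near Saturday's 1.48, with a floor of 17.6%. That late share of Thursday's flask stands beside Saturday's 35.5% at 15 min.

All constants were drawn at random within sensible limits; the flask was simulated.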